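Retrosynthesis: cut (i) the biaryl bond between two O‑benzylated chloro‑"olivil" halves (Suzuki–Miyaura); (ii) in each oxolane the C3–C4 ring bond together with the C–O bond of the 4‑CH2OH arm; (iii) C3–CH2Ar (Weinreb ketone synthesis), O1–C2 (Williamson) and C4–C5 (vinyl Grignard).
Enabling feature: in each oxolane (O1, C2, C3, C4, C5) the tertiary carbinol C3 and the CH2OH on C4 form a 1,3‑diol and O1 lies two bonds from C3, so the ring is the 5‑exo product of a 3‑oxahex‑5‑enyl ketyl (ketone at C3, vinyl on C5) whose terminal carbon is oxygenated.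
Forward: 5‑chlorovanillin → (S)‑allyl alcohol → keto‑olefin → first oxolane (the one whose 5‑aryl ring enters the biaryl, step 7) → boronate; O‑benzylvanillin → (S)‑allyl alcohol → keto‑olefin → second oxolane (the one whose 3‑benzyl ring enters the biaryl, step 15, last ring closure) → biaryl coupling → debenzylation.
Stereochemistry: C5 of each oxolane from lipase kinetic resolution of the 1‑arylallyl alcohol (S); C4 and C3 from substrate control in the ketyl–olefin closure (4,5‑trans; 3‑OH trans to the 4‑CH2OH arm), giving (3S,4R,5S) in both rings.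

Key step: step 15

Remark: each oxolane is numbered O1, C2 (CH2), C3 (C–OH), C4 (CH–CH2OH), C5 (CH–aryl); the lipase is assumed to show its usual preference for acylating the (R)‑enantiomer of these 1‑arylallyl alcohols.

Step 1
Reactants: 1 5-chlorovanillin (3-chloro-4-hydroxy-5-methoxybenzaldehyde)
Product: 2 4-(benzyloxy)-3-chloro-5-methoxybenzaldehyde
Conditions: BnBr, K2CO3, DMF, 60 °C
Reagents that add atoms: benzyl bromide BrCc1ccccc1
Why: Williamson etherification of the phenoxide; the benzyl ether should survive organomagnesium, SmI2 and Pd chemistry, and no stereocentre is involved.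

Step 2
Reactants: 2 4-(benzyloxy)-3-chloro-5-methoxybenzaldehyde; 3 vinylmagnesium bromide
Product: 4 rac-1-[4-(benzyloxy)-3-chloro-5-methoxyphenyl]prop-2-en-1-ol
Conditions: THF, −78 → 0 °C; aq. NH4Cl
Reagents that add atoms: none
Why: Grignard 1,2-addition to the aldehyde should give the racemic allylic alcohol; its carbinol centre (future C5) is resolved in step 3.

Step 3
Reactants: 4 rac-1-[4-(benzyloxy)-3-chloro-5-methoxyphenyl]prop-2-en-1-ol
Product: 5 (S)-1-[4-(benzyloxy)-3-chloro-5-methoxyphenyl]prop-2-en-1-ol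
Conditions: Novozym 435 (immobilised Candida antarctica lipase B), vinyl acetate (3 equiv), MTBE, 30 °C, run past half conversion; chromatography on Et3N-deactivated silica
Reagents that add atoms: none
Why: Lipase-catalysed kinetic resolution by transesterification; the enzyme should acylate the (R)-enantiomer (aryl large, vinyl medium), so the unreacted (S)-alcohol is recovered enantioenriched and fixes C5 of the first oxolane.

Step 4
Reactants: 5 (S)-1-[4-(benzyloxy)-3-chloro-5-methoxyphenyl]prop-2-en-1-ol; 6 2-chloro-N-methoxy-N-methylacetamide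
Product: 7 2-{[(1S)-1-[4-(benzyloxy)-3-chloro-5-methoxyphenyl]prop-2-en-1-yl]oxy}-N-methoxy-N-methylacetamide
Conditions: NaH, THF, 0 °C; then 6, Bu4NI (cat.), 0 °C → rt
Reagents that add atoms: none
Why: Williamson etherification (alkoxide SN2 on the α-chloro amide) forms the O1–C2 bond without touching the C–O bond of the stereocentre.

Step 5
Reactants: 8 [4-(benzyloxy)-3-methoxyphenyl]methanol
Product: 9 1-(benzyloxy)-4-(chloromethyl)-2-methoxybenzene
Conditions: SOCl2, CH2Cl2, 0 °C → rt
Reagents that add atoms: thionyl chloride O=S(Cl)Cl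
Why: Deoxychlorination of an electron-rich benzylic alcohol through its chlorosulfite; no stereocentre.

Step 6
Reactants: 9 1-(benzyloxy)-4-(chloromethyl)-2-methoxybenzene; 7 2-{[(1S)-1-[4-(benzyloxy)-3-chloro-5-methoxyphenyl]prop-2-en-1-yl]oxy}-N-methoxy-N-methylacetamide
Product: 11 1-{[(1S)-1-[4-(benzyloxy)-3-chloro-5-methoxyphenyl]prop-2-en-1-yl]oxy}-3-[4-(benzyloxy)-3-methoxyphenyl]propan-2-one, via benzylic Grignard reagent 10 (not isolated)
Conditions: Mg turnings, THF, 0 °C (slow addition of 9); then 7, THF, −78 → 0 °C; aq. NH4Cl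
Reagents that add atoms: none
Why: Weinreb ketone synthesis: the benzylic Grignard reagent adds once to the N-methoxy-N-methylamide (stable magnesium chelate) and the ketone is released only on work-up; the (S) centre is not involved.

Step 7
Reactants: 11 1-{[(1S)-1-[4-(benzyloxy)-3-chloro-5-methoxyphenyl]prop-2-en-1-yl]oxy}-3-[4-(benzyloxy)-3-methoxyphenyl]propan-2-one
Product: 14 (3S,4R,5S)-5-[4-(benzyloxy)-3-chloro-5-methoxyphenyl]-3-[4-(benzyloxy)-3-methoxybenzyl]-4-(hydroxymethyl)oxolan-3-ol, via alkylsamarium(III) alkoxide 12 (not isolated), via samarium(III) alkylperoxide 13 (not isolated)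
Conditions: SmI2 (0.1 M in THF, 2.5 equiv), HMPA (10 equiv), THF, 0 °C, slow addition of 11; then dry O2, −78 → 0 °C; then PPh3; aq. NaHCO3
Reagents that add atoms: dioxygen O=O
Why: SmI2–HMPA ketyl–olefin 5-exo-trig cyclisation with oxygenation of the alkylsamarium, as detailed for step 15: the C5 aryl group pseudo-equatorial should set C4 trans to it and the O–Sm group turned away from the alkene should set the C3 hydroxyl trans to the CH2OH arm, while the aryl chloride is not reduced under these conditions.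

Step 8
Reactants: 14 (3S,4R,5S)-5-[4-(benzyloxy)-3-chloro-5-methoxyphenyl]-3-[4-(benzyloxy)-3-methoxybenzyl]-4-(hydroxymethyl)oxolan-3-ol
Product: 15 (3S,4R,5S)-5-[4-(benzyloxy)-3-methoxy-5-(4,4,5,5-tetramethyl-1,3,2-dioxaborolan-2-yl)phenyl]-3-[4-(benzyloxy)-3-methoxybenzyl]-4-(hydroxymethyl)oxolan-3-ol
Conditions: B2pin2 (2 equiv), Pd2(dba)3 (2.5 mol%), XPhos (10 mol%), KOAc (3 equiv), 1,4-dioxane, 100 °C
Reagents that add atoms: bis(pinacolato)diboron CC1(C)OB(OC1(C)C)B1OC(C)(C)C(C)(C)O1
Why: Miyaura borylation of an electron-rich aryl chloride with a bulky biarylphosphine–Pd catalyst and acetate base; free alcohols and the stereocentres should be unaffected.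

Step 9
Reactants: 16 4-(benzyloxy)-3-methoxybenzaldehyde (O-benzylvanillin); 3 vinylmagnesium bromide
Product: 17 rac-1-[4-(benzyloxy)-3-methoxyphenyl]prop-2-en-1-ol
Conditions: THF, −78 → 0 °C; aq. NH4Cl
Reagents that add atoms: none
Why: Grignard 1,2-addition to the aldehyde should give the racemic allylic alcohol; its carbinol centre is resolved in step 10.

Step 10
Reactants: 17 rac-1-[4-(benzyloxy)-3-methoxyphenyl]prop-2-en-1-ol
Product: 18 (S)-1-[4-(benzyloxy)-3-methoxyphenyl]prop-2-en-1-ol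
Conditions: Novozym 435, vinyl acetate (3 equiv), MTBE, 30 °C, run past half conversion; chromatography on Et3N-deactivated silica
Reagents that add atoms: none
Why: Lipase-catalysed kinetic resolution by transesterification as in step 3; the (R)-enantiomer should be acylated and the (S)-alcohol recovered, which fixes C5 of the second oxolane.

Step 11
Reactants: 18 (S)-1-[4-(benzyloxy)-3-methoxyphenyl]prop-2-en-1-ol; 6 2-chloro-N-methoxy-N-methylacetamide
Product: 19 2-{[(1S)-1-[4-(benzyloxy)-3-methoxyphenyl]prop-2-en-1-yl]oxy}-N-methoxy-N-methylacetamide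
Conditions: NaH, THF, 0 °C; then 6, Bu4NI (cat.), 0 °C → rt
Reagents that add atoms: none
Why: Williamson etherification under basic conditions, which avoid ionisation of the acid-sensitive electron-rich allylic carbinol; the stereocentre is retained.

Step 12
Reactants: 2 4-(benzyloxy)-3-chloro-5-methoxybenzaldehyde
Product: 20 [4-(benzyloxy)-3-chloro-5-methoxyphenyl]methanol
Conditions: NaBH4, MeOH/THF, 0 °C
Reagents that add atoms: none
Why: Borohydride reduction of the aldehyde to the benzylic alcohol; no stereocentre.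

Step 13
Reactants: 20 [4-(benzyloxy)-3-chloro-5-methoxyphenyl]methanol
Product: 21 2-(benzyloxy)-1-chloro-5-(chloromethyl)-3-methoxybenzene
Conditions: SOCl2, CH2Cl2, 0 °C → rt
Reagents that add atoms: thionyl chloride O=S(Cl)Cl
Why: Deoxychlorination of the benzylic alcohol through its chlorosulfite; the aryl chloride is inert.

Step 14
Reactants: 21 2-(benzyloxy)-1-chloro-5-(chloromethyl)-3-methoxybenzene; 19 2-{[(1S)-1-[4-(benzyloxy)-3-methoxyphenyl]prop-2-en-1-yl]oxy}-N-methoxy-N-methylacetamide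
Product: 23 1-[4-(benzyloxy)-3-chloro-5-methoxyphenyl]-3-{[(1S)-1-[4-(benzyloxy)-3-methoxyphenyl]prop-2-en-1-yl]oxy}propan-2-one, via benzylic Grignard reagent 22 (not isolated)
Conditions: Mg turnings, THF, 0 °C (slow addition of 21); then 19, THF, −78 → 0 °C; aq. NH4Cl
Reagents that add atoms: none
Why: Weinreb ketone synthesis; magnesium should insert into the benzylic C–Cl bond and leave the aryl chloride alone, and single addition to the amide gives the ketone on work-up.

Step 15
Reactants: 23 1-[4-(benzyloxy)-3-chloro-5-methoxyphenyl]-3-{[(1S)-1-[4-(benzyloxy)-3-methoxyphenyl]prop-2-en-1-yl]oxy}propan-2-one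
Product: 26 (3S,4R,5S)-3-[4-(benzyloxy)-3-chloro-5-methoxybenzyl]-5-[4-(benzyloxy)-3-methoxyphenyl]-4-(hydroxymethyl)oxolan-3-ol, via alkylsamarium(III) alkoxide 24 (not isolated), via samarium(III) alkylperoxide 25 (not isolated)
Conditions: SmI2 (0.1 M in THF, 2.5 equiv), HMPA (10 equiv), THF, 0 °C, slow addition of 23; then dry O2, −78 → 0 °C; then PPh3; aq. NaHCO3
Reagents that add atoms: dioxygen O=O
Why: Single-electron transfer from SmI2–HMPA to the C3 ketone gives a ketyl radical anion that adds to the internal carbon of the vinyl group (new C3–C4 bond); the primary radical is reduced by a second SmI2 to the alkylsamarium 24, and O2 followed by PPh3 turns its C–Sm bond into the C–OH of the 4-hydroxymethyl arm. The closest known reaction type is the SmI2/HMPA ketyl–olefin cyclisation of unactivated olefinic ketones with capture of the resulting organosamarium by electrophiles, dioxygen among them. The oxolane closes in the 5-exo-trig mode of a 3-oxahex-5-enyl radical. C4 is controlled by the existing C5 stereocentre: the aryl group sits pseudo-equatorial in the chair-like transition state, so the new exocyclic CH2 ends trans to it (4R from 5S). C3 is controlled by the HMPA-loaded O–Sm(III) group of the ketyl, which turns away from the alkene, so the hydroxyl ends trans to the CH2O arm and cis to the C5 aryl, with the arylmethyl group cis to the arm (3S). The step needs ring closure to outrun expulsion of the α-alkoxide (C2–O1 cleavage) and radical reduction to outrun attack on the neighbouring arylmethyl ring; the oxygen atom in the tether speeds the 5-exo closure, inverse addition keeps SmI2 in excess over the ketone, and the aryl chloride and benzyl ethers are inert to SmI2–HMPA at 0 °C.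

Step 16
Reactants: 15 (3S,4R,5S)-5-[4-(benzyloxy)-3-methoxy-5-(4,4,5,5-tetramethyl-1,3,2-dioxaborolan-2-yl)phenyl]-3-[4-(benzyloxy)-3-methoxybenzyl]-4-(hydroxymethyl)oxolan-3-ol; 26 (3S,4R,5S)-3-[4-(benzyloxy)-3-chloro-5-methoxybenzyl]-5-[4-(benzyloxy)-3-methoxyphenyl]-4-(hydroxymethyl)oxolan-3-ol
Product: 27 tetra-O-benzyl ether of the target (biaryl-linked bis-oxolane with all four phenols benzylated)
Conditions: XPhos Pd G3 (3 mol%), K3PO4 (3 equiv), THF/H2O (4:1), 60 °C
Reagents that add atoms: none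
Why: Suzuki–Miyaura coupling (oxidative addition of the aryl chloride, transmetalation of the boronate, reductive elimination) forms a biaryl bond flanked by only one ortho substituent on each ring; free alcohols and all stereocentres are untouched.

Step 17
Reactants: 27 tetra-O-benzyl ether of the target
Product: 28 CNP0269573.1 (target)
Conditions: H2 (1 atm), 10% Pd/C, EtOAc/MeOH (1:1), rt, stopped at complete debenzylation
Reagents that add atoms: none
Why: Catalytic hydrogenolysis should cleave the four aryl benzyl ethers faster than the cyclic benzylic C5–O1 bonds under neutral conditions at 1 atm; no stereocentre is touched.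

Compound list
1 | 5-chlorovanillin (3-chloro-4-hydroxy-5-methoxybenzaldehyde) | COc1cc(C=O)cc(Cl)c1O | starting material
2 | 4-(benzyloxy)-3-chloro-5-methoxybenzaldehyde | COc1cc(C=O)cc(Cl)c1OCc1ccccc1 | intermediate
3 | vinylmagnesium bromide | C=C[Mg]Br | starting material
4 | rac-1-[4-(benzyloxy)-3-chloro-5-methoxyphenyl]prop-2-en-1-ol | COc1cc(C(O)C=C)cc(Cl)c1OCc1ccccc1 | intermediate
5 | (S)-1-[4-(benzyloxy)-3-chloro-5-methoxyphenyl]prop-2-en-1-ol | C=C[C@H](O)c1cc(OC)c(OCc2ccccc2)c(Cl)c1 | intermediate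
6 | 2-chloro-N-methoxy-N-methylacetamide | CON(C)C(=O)CCl | starting material
7 | 2-{[(1S)-1-[4-(benzyloxy)-3-chloro-5-methoxyphenyl]prop-2-en-1-yl]oxy}-N-methoxy-N-methylacetamide | C=C[C@H](OCC(=O)N(C)OC)c1cc(OC)c(OCc2ccccc2)c(Cl)c1 | intermediate
8 | [4-(benzyloxy)-3-methoxyphenyl]methanol | COc1cc(CO)ccc1OCc1ccccc1 | starting material
9 | 1-(benzyloxy)-4-(chloromethyl)-2-methoxybenzene | COc1cc(CCl)ccc1OCc1ccccc1 | intermediate
10 | [4-(benzyloxy)-3-methoxybenzyl]magnesium chloride | COc1cc(C[Mg]Cl)ccc1OCc1ccccc1 | intermediate (not isolated)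
11 | 1-{[(1S)-1-[4-(benzyloxy)-3-chloro-5-methoxyphenyl]prop-2-en-1-yl]oxy}-3-[4-(benzyloxy)-3-methoxyphenyl]propan-2-one | C=C[C@H](OCC(=O)Cc1ccc(OCc2ccccc2)c(OC)c1)c1cc(OC)c(OCc2ccccc2)c(Cl)c1 | intermediate
12 | alkylsamarium(III) alkoxide of 14 (SmI2 on the C3 oxygen and on the C4 methylene carbon) | COc1cc(C[C@@]2(O[Sm](I)I)CO[C@H](c3cc(OC)c(OCc4ccccc4)c(Cl)c3)[C@H]2C[Sm](I)I)ccc1OCc1ccccc1 | intermediate (not isolated)
13 | samarium(III) alkylperoxide of 14 (C4–CH2–O–O–SmI2, C3–O–SmI2) | COc1cc(C[C@@]2(O[Sm](I)I)CO[C@H](c3cc(OC)c(OCc4ccccc4)c(Cl)c3)[C@H]2COO[Sm](I)I)ccc1OCc1ccccc1 | intermediate (not isolated)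
14 | (3S,4R,5S)-5-[4-(benzyloxy)-3-chloro-5-methoxyphenyl]-3-[4-(benzyloxy)-3-methoxybenzyl]-4-(hydroxymethyl)oxolan-3-ol | COc1cc(C[C@@]2(O)CO[C@H](c3cc(OC)c(OCc4ccccc4)c(Cl)c3)[C@H]2CO)ccc1OCc1ccccc1 | intermediate
15 | (3S,4R,5S)-5-[4-(benzyloxy)-3-methoxy-5-(4,4,5,5-tetramethyl-1,3,2-dioxaborolan-2-yl)phenyl]-3-[4-(benzyloxy)-3-methoxybenzyl]-4-(hydroxymethyl)oxolan-3-ol | COc1cc(C[C@@]2(O)CO[C@H](c3cc(OC)c(OCc4ccccc4)c(B5OC(C)(C)C(C)(C)O5)c3)[C@H]2CO)ccc1OCc1ccccc1 | intermediate
16 | 4-(benzyloxy)-3-methoxybenzaldehyde (O-benzylvanillin) | COc1cc(C=O)ccc1OCc1ccccc1 | starting material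
17 | rac-1-[4-(benzyloxy)-3-methoxyphenyl]prop-2-en-1-ol | COc1cc(C(O)C=C)ccc1OCc1ccccc1 | intermediate
18 | (S)-1-[4-(benzyloxy)-3-methoxyphenyl]prop-2-en-1-ol | C=C[C@H](O)c1ccc(OCc2ccccc2)c(OC)c1 | intermediate
19 | 2-{[(1S)-1-[4-(benzyloxy)-3-methoxyphenyl]prop-2-en-1-yl]oxy}-N-methoxy-N-methylacetamide | C=C[C@H](OCC(=O)N(C)OC)c1ccc(OCc2ccccc2)c(OC)c1 | intermediate
20 | [4-(benzyloxy)-3-chloro-5-methoxyphenyl]methanol | COc1cc(CO)cc(Cl)c1OCc1ccccc1 | intermediate
21 | 2-(benzyloxy)-1-chloro-5-(chloromethyl)-3-methoxybenzene | COc1cc(CCl)cc(Cl)c1OCc1ccccc1 | intermediate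
22 | [4-(benzyloxy)-3-chloro-5-methoxybenzyl]magnesium chloride | COc1cc(C[Mg]Cl)cc(Cl)c1OCc1ccccc1 | intermediate (not isolated)
23 | 1-[4-(benzyloxy)-3-chloro-5-methoxyphenyl]-3-{[(1S)-1-[4-(benzyloxy)-3-methoxyphenyl]prop-2-en-1-yl]oxy}propan-2-one | C=C[C@H](OCC(=O)Cc1cc(OC)c(OCc2ccccc2)c(Cl)c1)c1ccc(OCc2ccccc2)c(OC)c1 | intermediate
24 | alkylsamarium(III) alkoxide of 26 (SmI2 on the C3 oxygen and on the C4 methylene carbon) | Clc1cc(C[C@@]2(O[Sm](I)I)CO[C@H](c3ccc(OCc4ccccc4)c(OC)c3)[C@H]2C[Sm](I)I)cc(OC)c1OCc1ccccc1 | intermediate (not isolated)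
25 | samarium(III) alkylperoxide of 26 (C4–CH2–O–O–SmI2, C3–O–SmI2) | Clc1cc(C[C@@]2(O[Sm](I)I)CO[C@H](c3ccc(OCc4ccccc4)c(OC)c3)[C@H]2COO[Sm](I)I)cc(OC)c1OCc1ccccc1 | intermediate (not isolated)
26 | (3S,4R,5S)-3-[4-(benzyloxy)-3-chloro-5-methoxybenzyl]-5-[4-(benzyloxy)-3-methoxyphenyl]-4-(hydroxymethyl)oxolan-3-ol | Clc1cc(C[C@@]2(O)CO[C@H](c3ccc(OCc4ccccc4)c(OC)c3)[C@H]2CO)cc(OC)c1OCc1ccccc1 | intermediate
27 | tetra-O-benzyl ether of the target | COc1cc(C[C@@]2(O)CO[C@H](c3cc(OC)c(OCc7ccccc7)c(-c4cc(C[C@@]5(O)CO[C@H](c6ccc(OCc8ccccc8)c(OC)c6)[C@H]5CO)cc(OC)c4OCc9ccccc9)c3)[C@H]2CO)ccc1OCc1ccccc1 | intermediate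
28 | CNP0269573.1 | COc1cc(C[C@@]2(O)CO[C@H](c3cc(OC)c(O)c(-c4cc(C[C@@]5(O)CO[C@H](c6ccc(O)c(OC)c6)[C@H]5CO)cc(OC)c4O)c3)[C@H]2CO)ccc1O | target

Total step count: 17. Longest linear sequence: 9 steps (1, 2, 3, 4, 6, 7, 8, 16, 17).

Steps most likely to fail

1. Step 15 (key step). After ring closure the primary radical or the alkylsamarium may be lost by hydrogen abstraction, protonation or attack on the cis arylmethyl ring before dioxygen captures it, and the capture by O2 may itself be inefficient. Fallback, setting out from 23 and coming back at 26: cross-metathesis of 23 with (Z)-but-2-ene-1,4-diyl diacetate [(H2IMes)(PCy3)Cl2Ru=CHPh, CH2Cl2, 40 °C] would give the allylic acetate (2E,4S)-4-{3-[4-(benzyloxy)-3-chloro-5-methoxyphenyl]-2-oxopropoxy}-4-[4-(benzyloxy)-3-methoxyphenyl]but-2-en-1-yl acetate F1. SmI2–HMPA would then close the same ring, but the alkylsamarium now sits β to the acetate and is consumed at once by β-elimination, so no external electrophile is needed. The product would be the vinyl compound (3S,4R,5S)-3-[4-(benzyloxy)-3-chloro-5-methoxybenzyl]-5-[4-(benzyloxy)-3-methoxyphenyl]-4-ethenyloxolan-3-ol F2, expected with the same stereochemical course. Lemieux–Johnson cleavage of the vinyl group (OsO4 cat., NaIO4, 2,6-lutidine, dioxane–water) and NaBH4 reduction in the same flask at 0 °C would give 26. This fallback does not remove the risk of α-alkoxide loss from the ketyl.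

2. Step 7. The same processes as in step 15 (loss of the radical or alkylsamarium before oxygenation), here on the regioisomeric keto-olefin. Fallback, setting out from 11 and coming back at 14: cross-metathesis of 11 with (Z)-but-2-ene-1,4-diyl diacetate would give the allylic acetate (2E,4S)-4-[4-(benzyloxy)-3-chloro-5-methoxyphenyl]-4-{3-[4-(benzyloxy)-3-methoxyphenyl]-2-oxopropoxy}but-2-en-1-yl acetate F3. SmI2–HMPA ketyl–olefin closure with β-elimination of acetate would give the vinyl compound (3S,4R,5S)-5-[4-(benzyloxy)-3-chloro-5-methoxyphenyl]-3-[4-(benzyloxy)-3-methoxybenzyl]-4-ethenyloxolan-3-ol F4. Oxidative cleavage of the vinyl group and NaBH4 reduction would give 14.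

3. Step 16. Protodeboronation of the electron-rich, ortho-alkoxy arylboronate in warm aqueous base may outpace oxidative addition and transmetalation at the electron-rich, ortho-substituted aryl chloride. Fallback, setting out from 15 and coming back at 27: treatment of 15 with KHF2 in MeOH–H2O would give the slow-release nucleophile potassium {2-(benzyloxy)-5-[(2S,3R,4S)-4-[4-(benzyloxy)-3-methoxybenzyl]-4-hydroxy-3-(hydroxymethyl)oxolan-2-yl]-3-methoxyphenyl}trifluoroborate F5. Coupling of F5 with 26 under organotrifluoroborate conditions (Pd(OAc)2, RuPhos, K2CO3, toluene–H2O, 85 °C) would give 27.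

Further compounds
F1 | step 15 | (2E,4S)-4-{3-[4-(benzyloxy)-3-chloro-5-methoxyphenyl]-2-oxopropoxy}-4-[4-(benzyloxy)-3-methoxyphenyl]but-2-en-1-yl acetate | CC(=O)OC/C=C/[C@H](OCC(=O)Cc1cc(OC)c(OCc2ccccc2)c(Cl)c1)c1ccc(OCc2ccccc2)c(OC)c1
F2 | step 15 | (3S,4R,5S)-3-[4-(benzyloxy)-3-chloro-5-methoxybenzyl]-5-[4-(benzyloxy)-3-methoxyphenyl]-4-ethenyloxolan-3-ol | Clc1cc(C[C@@]2(O)CO[C@H](c3ccc(OCc4ccccc4)c(OC)c3)[C@H]2C=C)cc(OC)c1OCc1ccccc1
F3 | step 7 | (2E,4S)-4-[4-(benzyloxy)-3-chloro-5-methoxyphenyl]-4-{3-[4-(benzyloxy)-3-methoxyphenyl]-2-oxopropoxy}but-2-en-1-yl acetate | CC(=O)OC/C=C/[C@H](OCC(=O)Cc1ccc(OCc2ccccc2)c(OC)c1)c1cc(OC)c(OCc2ccccc2)c(Cl)c1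
F4 | step 7 | (3S,4R,5S)-5-[4-(benzyloxy)-3-chloro-5-methoxyphenyl]-3-[4-(benzyloxy)-3-methoxybenzyl]-4-ethenyloxolan-3-ol | COc1cc(C[C@@]2(O)CO[C@H](c3cc(OC)c(OCc4ccccc4)c(Cl)c3)[C@H]2C=C)ccc1OCc1ccccc1
F5 | step 16 | potassium {2-(benzyloxy)-5-[(2S,3R,4S)-4-[4-(benzyloxy)-3-methoxybenzyl]-4-hydroxy-3-(hydroxymethyl)oxolan-2-yl]-3-methoxyphenyl}trifluoroborate | COc1cc(C[C@@]2(O)CO[C@H](c3cc(OC)c(OCc4ccccc4)c([B-](F)(F)F)c3)[C@H]2CO)ccc1OCc1ccccc1.[K+]
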